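**Plan**

- Retrosynthesis: the two phenols are unmasked last, and the C4 ketone is traced back to a temporary cis-C4 carbinol. The pyranone is then cut at O1–C2 (oxa-Michael) and at C2–C3 (aldol), giving an A-ring acetophenone and a B-ring benzaldehyde.
- The three aryl–prenyl bonds are cut at the stage of the simple phenols (phenoxide C-alkylation), before any heterocycle exists.
- Forward: prenylated ketone and prenylated aldehyde → Claisen–Schmidt chalcone → 6-endo oxa-Michael closure to the racemic flavanone.
- Enabling feature: O1–C2 lies β to the C4 carbonyl and C3 carries acidic hydrogens, so C2 epimerises through E1cB ring opening to the achiral 2'-hydroxychalcone.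
- Stereochemistry: a dynamic kinetic asymmetric transfer hydrogenation of the C4 ketone funnels both enantiomers into the (2S,4S)-cis-flavan-4-ol. Re-oxidation removes the auxiliary C4 centre and leaves 2S.

Key step: step 7

Assumption: the (S,S)-TsDPEN–Ru catalyst is taken to follow the usual aryl alkyl ketone model and deliver the 4S carbinol; the mirror-image catalyst would be used should the opposite sense be found.

**Step 1**
Reactants: 1 2,4-dihydroxyacetophenone; 2 prenyl bromide (1-bromo-3-methylbut-2-ene)
Product: 3 1-[2,4-dihydroxy-3,5-bis(3-methylbut-2-enyl)phenyl]ethanone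
Conditions: prenyl bromide (2.2 equiv), 10% aq. KOH, 0 °C → rt
Reagents that add atoms: prenyl bromide, CC(C)=CCBr
Why: Phenoxide C-alkylation in water (solvated oxygen, soft allylic electrophile) should place a prenyl group on each carbon ortho to the 4-oxygen (C3 and C5), a known direct C-prenylation of resacetophenone.

**Step 2**
Reactants: 3 1-[2,4-dihydroxy-3,5-bis(3-methylbut-2-enyl)phenyl]ethanone; 4 chloromethyl methyl ether
Product: 5 1-[2-hydroxy-4-(methoxymethoxy)-3,5-bis(3-methylbut-2-enyl)phenyl]ethanone
Conditions: MOMCl, iPr2NEt, CH2Cl2, 0 °C → rt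
Reagents that add atoms: chloromethyl methyl ether, COCCl
Why: Williamson-type MOM protection should take only the 4-hydroxyl, because the 2-hydroxyl is chelated to the ketone and stays free for the later ring closure.

**Step 3**
Reactants: 6 4-hydroxybenzaldehyde; 2 prenyl bromide
Product: 7 4-hydroxy-3-(3-methylbut-2-enyl)benzaldehyde
Conditions: prenyl bromide (1 equiv), 10% aq. KOH, rt
Reagents that add atoms: prenyl bromide, CC(C)=CCBr
Why: Aqueous phenoxide C-alkylation ortho to the hydroxyl is a known, if modest, entry to this aldehyde; the para position is blocked by the formyl group.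

**Step 4**
Reactants: 7 4-hydroxy-3-(3-methylbut-2-enyl)benzaldehyde; 4 chloromethyl methyl ether
Product: 8 4-(methoxymethoxy)-3-(3-methylbut-2-enyl)benzaldehyde
Conditions: MOMCl, iPr2NEt, CH2Cl2, 0 °C → rt
Reagents that add atoms: chloromethyl methyl ether, COCCl
Why: MOM protection removes the phenoxide that would otherwise deactivate the aldehyde in the base-mediated condensation.

**Step 5**
Reactants: 5 1-[2-hydroxy-4-(methoxymethoxy)-3,5-bis(3-methylbut-2-enyl)phenyl]ethanone; 8 4-(methoxymethoxy)-3-(3-methylbut-2-enyl)benzaldehyde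
Product: 10 (E)-1-[2-hydroxy-4-(methoxymethoxy)-3,5-bis(3-methylbut-2-enyl)phenyl]-3-[4-(methoxymethoxy)-3-(3-methylbut-2-enyl)phenyl]prop-2-en-1-one, via β-hydroxy ketone aldol adduct 9 (not isolated)
Conditions: KOH, EtOH–H2O, 0 °C → rt; dilute HCl on work-up
Reagents that add atoms: none
Why: Claisen–Schmidt condensation (aldol addition, then E1cB dehydration) should give the conjugated E-chalcone; MOM ethers and prenyl groups are stable to hydroxide.

**Step 6**
Reactants: 10 the (E)-chalcone
Product: 11 rac-7-(methoxymethoxy)-2-[4-(methoxymethoxy)-3-(3-methylbut-2-enyl)phenyl]-6,8-bis(3-methylbut-2-enyl)chroman-4-one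
Conditions: NaOAc, EtOH, reflux; unreacted chalcone recycled
Reagents that add atoms: none
Why: Base-mediated intramolecular oxa-Michael addition (6-endo-trig) of the 2'-phenol closes the pyranone; no stereocontrol is needed here because C2 is corrected in step 7.

**Step 7**
Reactants: 11 the racemic bis-MOM flavanone
Product: 12 (2S,4S)-7-(methoxymethoxy)-2-[4-(methoxymethoxy)-3-(3-methylbut-2-enyl)phenyl]-6,8-bis(3-methylbut-2-enyl)chroman-4-ol (2,4-cis), via ring-opened chalcone 10 (not isolated)
Conditions: RuCl[(S,S)-TsDPEN](p-cymene) (2 mol %), HCO2H, DBU (in excess over HCO2H), MeCN, 40 °C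
Reagents that add atoms: none
Why: DBU removes a C3 proton and the enolate expels the O1 phenoxide (E1cB), giving the achiral chalcone phenoxide of 10, which recloses by 6-endo-trig oxa-Michael addition, so the two enantiomers of 11 interconvert continuously while the Ru–H/N–H catalyst reduces the C4 ketone by outer-sphere hydride transfer. The closest known reaction type is dynamic kinetic asymmetric transfer hydrogenation of 2-substituted chroman-4-ones with elimination-induced racemisation, alongside the kinetic resolution of flavanones by the same catalyst family. The pyranone ring is the only ring opened and reclosed, and its closure mode is 6-endo-trig. C4 is set by the catalyst (aryl alkyl ketone model, 4S with the (S,S) ligand), and C2 is selected by the substrate: hydride adds to the face anti to the pseudo-equatorial C2 aryl group, so only the 2S enantiomer is matched and gives the cis alcohol. The step needs racemisation faster than reduction of the mismatched enantiomer, which the excess amidine base and the good phenoxide leaving group should secure, and C=O reduction faster than conjugate reduction of the low-concentration chalcone phenoxide, which is deactivated as an anion. The MOM ethers keep the 7- and 4'-oxygens from forming phenoxides that would deactivate the ketone, and the three trisubstituted prenyl alkenes are inert to the transfer-hydrogenation catalyst.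

**Step 8**
Reactants: 12 the (2S,4S)-cis-flavan-4-ol
Product: 13 (2S)-7-(methoxymethoxy)-2-[4-(methoxymethoxy)-3-(3-methylbut-2-enyl)phenyl]-6,8-bis(3-methylbut-2-enyl)chroman-4-one
Conditions: Dess–Martin periodinane, CH2Cl2, 0 °C → rt
Reagents that add atoms: none
Why: Dess–Martin oxidation of the benzylic alcohol removes the auxiliary C4 centre under base-free conditions, so C2 cannot epimerise by ring opening and the prenyl alkenes are untouched.

**Step 9**
Reactants: 13 the (2S)-bis-MOM flavanone
Product: 14 (2S)-7-hydroxy-2-[4-hydroxy-3-(3-methylbut-2-enyl)phenyl]-6,8-bis(3-methylbut-2-enyl)chroman-4-one (target)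
Conditions: 3 M aq. HCl (catalytic), MeOH, 40 °C, stopped as soon as conversion is complete
Reagents that add atoms: none
Why: Acid-catalysed acetal exchange with methanol removes both MOM groups under conditions commonly used on prenylated flavanones; acid does not open the pyranone, so the 2S configuration is retained.

**Compound list**

1 | 2,4-dihydroxyacetophenone | CC(=O)c1ccc(O)cc1O | starting material
2 | prenyl bromide | CC(C)=CCBr | starting material
3 | 1-[2,4-dihydroxy-3,5-bis(3-methylbut-2-enyl)phenyl]ethanone | CC(=O)c1cc(CC=C(C)C)c(O)c(CC=C(C)C)c1O | intermediate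
4 | chloromethyl methyl ether | COCCl | starting material
5 | 1-[2-hydroxy-4-(methoxymethoxy)-3,5-bis(3-methylbut-2-enyl)phenyl]ethanone | CC(=O)c1cc(CC=C(C)C)c(OCOC)c(CC=C(C)C)c1O | intermediate
6 | 4-hydroxybenzaldehyde | O=Cc1ccc(O)cc1 | starting material
7 | 4-hydroxy-3-(3-methylbut-2-enyl)benzaldehyde | CC(C)=CCc1cc(C=O)ccc1O | intermediate
8 | 4-(methoxymethoxy)-3-(3-methylbut-2-enyl)benzaldehyde | CC(C)=CCc1cc(C=O)ccc1OCOC | intermediate
9 | rac-3-hydroxy-1-[2-hydroxy-4-(methoxymethoxy)-3,5-bis(3-methylbut-2-enyl)phenyl]-3-[4-(methoxymethoxy)-3-(3-methylbut-2-enyl)phenyl]propan-1-one | COCOc1ccc(C(O)CC(=O)c2cc(CC=C(C)C)c(OCOC)c(CC=C(C)C)c2O)cc1CC=C(C)C | intermediate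
10 | (E)-1-[2-hydroxy-4-(methoxymethoxy)-3,5-bis(3-methylbut-2-enyl)phenyl]-3-[4-(methoxymethoxy)-3-(3-methylbut-2-enyl)phenyl]prop-2-en-1-one | COCOc1ccc(/C=C/C(=O)c2cc(CC=C(C)C)c(OCOC)c(CC=C(C)C)c2O)cc1CC=C(C)C | intermediate
11 | rac-7-(methoxymethoxy)-2-[4-(methoxymethoxy)-3-(3-methylbut-2-enyl)phenyl]-6,8-bis(3-methylbut-2-enyl)chroman-4-one | COCOc1ccc(C2CC(=O)c3cc(CC=C(C)C)c(OCOC)c(CC=C(C)C)c3O2)cc1CC=C(C)C | intermediate
12 | (2S,4S)-7-(methoxymethoxy)-2-[4-(methoxymethoxy)-3-(3-methylbut-2-enyl)phenyl]-6,8-bis(3-methylbut-2-enyl)chroman-4-ol | COCOc1ccc([C@@H]2C[C@H](O)c3cc(CC=C(C)C)c(OCOC)c(CC=C(C)C)c3O2)cc1CC=C(C)C | intermediate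
13 | (2S)-7-(methoxymethoxy)-2-[4-(methoxymethoxy)-3-(3-methylbut-2-enyl)phenyl]-6,8-bis(3-methylbut-2-enyl)chroman-4-one | COCOc1ccc([C@@H]2CC(=O)c3cc(CC=C(C)C)c(OCOC)c(CC=C(C)C)c3O2)cc1CC=C(C)C | intermediate
14 | (2S)-7-hydroxy-2-[4-hydroxy-3-(3-methylbut-2-enyl)phenyl]-6,8-bis(3-methylbut-2-enyl)chroman-4-one | CC(C)=CCc1cc([C@@H]2CC(=O)c3cc(CC=C(C)C)c(O)c(CC=C(C)C)c3O2)ccc1O | target

**Step count**

Total steps: 9. Longest linear sequence: 7 (steps 1, 2, 5, 6, 7, 8, 9).

**Steps most likely to fail**

1. Step 7. Ring-opening racemisation may be slower than reduction of the mismatched enantiomer, which would erode enantio- and diastereoselectivity, and the transient chalcone may undergo conjugate reduction. Fallback: set out from 11 and run a classical kinetic resolution by asymmetric transfer hydrogenation without added strong base (Cp*RhCl[(R,R)-TsDPEN], HCO2H/Et3N, EtOAc, rt, stopped near half conversion). The 2R enantiomer should be reduced to (2R,4R)-7-(methoxymethoxy)-2-[4-(methoxymethoxy)-3-(3-methylbut-2-enyl)phenyl]-6,8-bis(3-methylbut-2-enyl)chroman-4-ol F1, while the unreacted 2S ketone is 13 itself, so the route is rejoined at 13 and step 8 is not needed. F1 would be recycled by Dess–Martin oxidation to (2R)-7-(methoxymethoxy)-2-[4-(methoxymethoxy)-3-(3-methylbut-2-enyl)phenyl]-6,8-bis(3-methylbut-2-enyl)chroman-4-one F2, followed by DBU-mediated equilibration through 10 back to racemic 11.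

2. Step 1. O-alkylation, incomplete alkylation and geminal over-alkylation may compete, giving poor control over the double C-prenylation. Fallback: set out from 1 and build each prenyl group by O-tert-prenylation and aromatic Claisen rearrangement. Pd(PPh3)4 and methyl 2-methylbut-3-en-2-yl carbonate in THF should give 1-[2-hydroxy-4-(2-methylbut-3-en-2-yloxy)phenyl]ethanone F3. Heating in N,N-diethylaniline should trigger the [3,3] shift to the carbon between the two oxygens and give 1-[2,4-dihydroxy-3-(3-methylbut-2-enyl)phenyl]ethanone F4. A second Pd-catalysed O-tert-prenylation should give 1-[2-hydroxy-4-(2-methylbut-3-en-2-yloxy)-3-(3-methylbut-2-enyl)phenyl]ethanone F5, whose Claisen rearrangement can only go to C5 and should return the route to 3.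

3. Step 6. The chalcone–flavanone equilibrium may lie unfavourably for the chelated 2'-hydroxyl, giving incomplete ring closure, and the ring may reopen during purification. Fallback: set out from 5 and 8 and close O1–C2 by substitution instead of conjugate addition. The dianion of 5 (LDA, 2.2 equiv, THF, −78 °C) should add to 8 and, after NH4Cl quench, allow isolation of the aldol adduct 9. Intramolecular Mitsunobu etherification (PPh3, DIAD, THF, 0 °C) of the 2'-phenol onto the benzylic carbinol should then give 11, where the route is rejoined; this fallback makes no compound outside the list (F0).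

**Further compounds**

F1 | step 7 | (2R,4R)-7-(methoxymethoxy)-2-[4-(methoxymethoxy)-3-(3-methylbut-2-enyl)phenyl]-6,8-bis(3-methylbut-2-enyl)chroman-4-ol | COCOc1ccc([C@H]2C[C@@H](O)c3cc(CC=C(C)C)c(OCOC)c(CC=C(C)C)c3O2)cc1CC=C(C)C
F2 | step 7 | (2R)-7-(methoxymethoxy)-2-[4-(methoxymethoxy)-3-(3-methylbut-2-enyl)phenyl]-6,8-bis(3-methylbut-2-enyl)chroman-4-one | COCOc1ccc([C@H]2CC(=O)c3cc(CC=C(C)C)c(OCOC)c(CC=C(C)C)c3O2)cc1CC=C(C)C
F3 | step 1 | 1-[2-hydroxy-4-(2-methylbut-3-en-2-yloxy)phenyl]ethanone | CC(=O)c1ccc(OC(C)(C)C=C)cc1O
F4 | step 1 | 1-[2,4-dihydroxy-3-(3-methylbut-2-enyl)phenyl]ethanone | CC(=O)c1ccc(O)c(CC=C(C)C)c1O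
F5 | step 1 | 1-[2-hydroxy-4-(2-methylbut-3-en-2-yloxy)-3-(3-methylbut-2-enyl)phenyl]ethanone | CC(=O)c1ccc(OC(C)(C)C=C)c(CC=C(C)C)c1O
F0 | step 6 | none | none
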